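**Retrosynthetic overview**
1. Target 17 comes from silyl ether 16 by Si–O cleavage. The pyran ring of 16 is cut at O1–C2 and at C4–C4a, which leads to resorcinol 12 and phenyl vinyl ketone 13.
2. Enabling feature: in 12, ring A is a phloroglucinol ring with a mirror plane through the OMe-bearing carbon (future C5) and the benzofuranyl-bearing carbon (future C8). The two hydroxyls (future O1 and O7) and the two ring CH carbons (future C4a and C6) are pairwise equivalent, and each CH is ortho to one OH and para to the other. A three-carbon unit can therefore be attached carbon-first and closed from O1 onto C2 at either edge with the same result.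
3. 12 comes from benzofuran 11, whose furan ring is made by Sonogashira coupling and 5-endo-dig closure of iodophenol 5 (ring D) with alkyne 9 (ring A, both oxygens masked as MOM ethers).
4. 5 derives from 3-methoxy-2-methylphenol (silylation, C–H borylation/oxidation, iodination). 9 derives from 2',6'-dihydroxy-4'-methoxyacetophenone (MOM protection, ketone-to-alkyne conversion).
5. Order of ring formation: furan ring (step 6), then pyran ring together with the C2 stereocenter (step 8).

Key step: step 8

Remark on the chemistry: flavan numbering (O1, C2, C3, C4, C4a, C5 to C8, C8a) is used for the chroman part. Ring A is its benzo ring and ring D is the benzo ring of the benzofuran.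
Remark on the chemistry: the sense of induction of the chiral acid in step 8 cannot be derived from a close analogue. The (R) acid is written, and its mirror image would be used if screening shows the opposite sense.

**Route**

Step 1
Reactants: 1 3-methoxy-2-methylphenol
Product: 2 triisopropyl(3-methoxy-2-methylphenoxy)silane
Conditions: TIPSCl, imidazole, DMF, rt
Reagents that add atoms: triisopropylsilyl chloride, CC(C)[Si](Cl)(C(C)C)C(C)C
Why: Standard imidazole-promoted O-silylation of a phenol; the bulky silyl ether is chosen because it later shields its neighbouring ring position.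

Step 2
Reactants: 2 triisopropyl(3-methoxy-2-methylphenoxy)silane
Product: 4 3-methoxy-4-methyl-5-[(triisopropylsilyl)oxy]phenol, via arylboronate 3 (not isolated)
Conditions: [Ir(OMe)(cod)]2 (1.5 mol%), 4,4'-di-tert-butyl-2,2'-bipyridine (3 mol%), B2pin2, THF, 80 °C; then KHSO5 (Oxone, 2KHSO5·KHSO4·K2SO4), acetone–H2O, rt
Reagents that add atoms: potassium peroxymonosulfate, [K+].[O-]S(=O)(=O)OO
Why: Iridium-catalysed aromatic C–H borylation is sterically controlled and should take the only ring C–H without an ortho substituent (para to the methyl group), and oxidation of the arylboronate in the same flask should give the phenol (one-pot borylation–oxidation).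

Step 3
Reactants: 4 3-methoxy-4-methyl-5-[(triisopropylsilyl)oxy]phenol
Product: 5 2-iodo-3-methoxy-4-methyl-5-[(triisopropylsilyl)oxy]phenol
Conditions: NIS (1.0 equiv), CH2Cl2, −40 °C → 0 °C
Reagents that add atoms: N-iodosuccinimide, O=C1CCC(=O)N1I
Why: Electrophilic aromatic iodination ortho to the free phenol: the para position carries the methyl group, and of the two ortho positions the one beside OTIPS is shielded by the isopropyl groups, so iodine should enter between OH and OMe.

Step 4
Reactants: 6 1-(2,6-dihydroxy-4-methoxyphenyl)ethan-1-one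
Product: 7 1-[4-methoxy-2,6-bis(methoxymethoxy)phenyl]ethan-1-one
Conditions: NaH (2.4 equiv), MOMCl, DMF, 0 °C → rt
Reagents that add atoms: chloromethyl methyl ether, COCCl
Why: Williamson-type O-alkylation of both chelated phenoxides, which are far more acidic than the acetyl α-position, gives the bis-MOM ether.

Step 5
Reactants: 7 1-[4-methoxy-2,6-bis(methoxymethoxy)phenyl]ethan-1-one
Product: 9 2-ethynyl-5-methoxy-1,3-bis(methoxymethoxy)benzene, via enol phosphate 8 (not isolated)
Conditions: LiN(iPr)2 (LDA, 1.1 equiv), THF, −78 °C; ClP(O)(OEt)2; then LDA (2.3 equiv), −78 °C → rt; aq. NH4Cl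
Reagents that add atoms: none
Why: Ketone-to-alkyne conversion by kinetic enolate trapping as the enol phosphate and base-induced β-elimination, a standard sequence for aryl methyl ketones that fixes the alkyne at the ring carbon between the two MOM ethers.

Step 6
Reactants: 5 2-iodo-3-methoxy-4-methyl-5-[(triisopropylsilyl)oxy]phenol; 9 2-ethynyl-5-methoxy-1,3-bis(methoxymethoxy)benzene
Product: 11 triisopropyl({4-methoxy-2-[4-methoxy-2,6-bis(methoxymethoxy)phenyl]-5-methyl-1-benzofuran-6-yl}oxy)silane, via alkynylphenol 10 (not isolated)
Conditions: PdCl2(PPh3)2 (5 mol%), CuI (10 mol%), Et3N–DMF, 70 °C, degassed, 9 added slowly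
Reagents that add atoms: none
Why: Sonogashira coupling followed in the same flask by base/copper-assisted 5-endo-dig addition of the ortho phenol to the alkyne (benzofuran heteroannulation); since both ring A oxygens are MOM ethers, only the ring D hydroxyl can close the furan ring.

Step 7
Reactants: 11 triisopropyl({4-methoxy-2-[4-methoxy-2,6-bis(methoxymethoxy)phenyl]-5-methyl-1-benzofuran-6-yl}oxy)silane
Product: 12 5-methoxy-2-{4-methoxy-5-methyl-6-[(triisopropylsilyl)oxy]-1-benzofuran-2-yl}benzene-1,3-diol
Conditions: TsOH·H2O (cat.), MeOH–THF, 45 °C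
Reagents that add atoms: none
Why: Acid-catalysed transacetalisation to methanol removes both MOM groups, whereas the hindered aryl triisopropylsilyl ether should persist, and this unveils the mirror-symmetric resorcinol.

Step 8
Reactants: 12 5-methoxy-2-{4-methoxy-5-methyl-6-[(triisopropylsilyl)oxy]-1-benzofuran-2-yl}benzene-1,3-diol; 13 1-phenylprop-2-en-1-one (phenyl vinyl ketone)
Product: 16 (2S)-5-methoxy-8-{4-methoxy-5-methyl-6-[(triisopropylsilyl)oxy]-1-benzofuran-2-yl}-2-phenyl-3,4-dihydro-2H-chromen-7-ol, via aryl ketone 14 (not isolated), via 4H-chromene 15 (not isolated)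
Conditions: 13 (1.05 equiv, slow addition), (R)-3,3'-bis(2,4,6-triisopropylphenyl)-1,1'-binaphthalene-2,2'-diyl N-(trifluoromethylsulfonyl)phosphoramide (10 mol%), 5 Å MS, toluene, 0 °C → rt; then diethyl 2,6-dimethyl-1,4-dihydropyridine-3,5-dicarboxylate (Hantzsch ester, 1.4 equiv), 35 °C, same flask
Reagents that add atoms: none
Why: Proposed new method: the chiral acid should first promote Friedel–Crafts conjugate addition of a ring A carbon of 12 to enone 13 to give ketone 14, whose neighbouring hydroxyl adds to the ketone carbon; loss of water gives 4H-chromene 15 in equilibrium with the 2-phenylchroman-2-ylium ion, and the Hantzsch ester transfers hydride to C2 of this cation inside its ion pair with the chiral phosphoramide anion. The closest known reaction types are the acid-catalysed annulation of phenols with vinyl ketones to 2-hydroxychromans and 4H-chromenes, the ionic hydrogenation of such hemiketals to chromans, and counteranion-directed Hantzsch ester reductions of iminium and benzopyrylium ions with chiral phosphoric acids; their fusion into one enantioselective annulation is what is new. One ring is closed, the pyran ring: after the intermolecular C4–C4a bond, the O1–C2 bond forms by 6-exo-trig attack of the phenol oxygen on the carbonyl group. The only new stereocenter, C2, is set in the hydride transfer, and its S configuration is to be controlled by the chiral counteranion, which blocks one face of the planar oxocarbenium ion. The step needs C-alkylation at one defined ring A position and cyclisation by one defined hydroxyl, and the mirror plane of 12 makes both CH positions and both hydroxyls equivalent, so that either edge leads to the same flavan; ring D is less nucleophilic than the dihydroxy ring A and its only free CH is shielded by the OTIPS group. Adding the Hantzsch ester only after 13 is consumed should keep the enone from being reduced.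

Step 9
Reactants: 16 (2S)-5-methoxy-8-{4-methoxy-5-methyl-6-[(triisopropylsilyl)oxy]-1-benzofuran-2-yl}-2-phenyl-3,4-dihydro-2H-chromen-7-ol
Product: 17 (2S)-8-(6-hydroxy-4-methoxy-5-methyl-1-benzofuran-2-yl)-5-methoxy-2-phenyl-3,4-dihydro-2H-chromen-7-ol
Conditions: Bu4NF, AcOH, THF, 0 °C
Reagents that add atoms: none
Why: Fluoride-induced cleavage of the aryl silyl ether under acetic acid buffering, conditions that should leave the benzylic ether stereocenter at C2 untouched.

**Compound list**
1 | 3-methoxy-2-methylphenol | COc1cccc(O)c1C | starting material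
2 | triisopropyl(3-methoxy-2-methylphenoxy)silane | COc1cccc(O[Si](C(C)C)(C(C)C)C(C)C)c1C | intermediate
3 | triisopropyl[3-methoxy-2-methyl-5-(4,4,5,5-tetramethyl-1,3,2-dioxaborolan-2-yl)phenoxy]silane | COc1cc(B2OC(C)(C)C(C)(C)O2)cc(O[Si](C(C)C)(C(C)C)C(C)C)c1C | intermediate
4 | 3-methoxy-4-methyl-5-[(triisopropylsilyl)oxy]phenol | COc1cc(O)cc(O[Si](C(C)C)(C(C)C)C(C)C)c1C | intermediate
5 | 2-iodo-3-methoxy-4-methyl-5-[(triisopropylsilyl)oxy]phenol | COc1c(I)c(O)cc(O[Si](C(C)C)(C(C)C)C(C)C)c1C | intermediate
6 | 1-(2,6-dihydroxy-4-methoxyphenyl)ethan-1-one | COc1cc(O)c(C(C)=O)c(O)c1 | starting material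
7 | 1-[4-methoxy-2,6-bis(methoxymethoxy)phenyl]ethan-1-one | COCOc1cc(OC)cc(OCOC)c1C(C)=O | intermediate
8 | diethyl 1-[4-methoxy-2,6-bis(methoxymethoxy)phenyl]ethenyl phosphate | C=C(OP(=O)(OCC)OCC)c1c(OCOC)cc(OC)cc1OCOC | intermediate
9 | 2-ethynyl-5-methoxy-1,3-bis(methoxymethoxy)benzene | C#Cc1c(OCOC)cc(OC)cc1OCOC | intermediate
10 | 2-{[4-methoxy-2,6-bis(methoxymethoxy)phenyl]ethynyl}-3-methoxy-4-methyl-5-[(triisopropylsilyl)oxy]phenol | COCOc1cc(OC)cc(OCOC)c1C#Cc1c(O)cc(O[Si](C(C)C)(C(C)C)C(C)C)c(C)c1OC | intermediate
11 | triisopropyl({4-methoxy-2-[4-methoxy-2,6-bis(methoxymethoxy)phenyl]-5-methyl-1-benzofuran-6-yl}oxy)silane | COCOc1cc(OC)cc(OCOC)c1-c1cc2c(OC)c(C)c(O[Si](C(C)C)(C(C)C)C(C)C)cc2o1 | intermediate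
12 | 5-methoxy-2-{4-methoxy-5-methyl-6-[(triisopropylsilyl)oxy]-1-benzofuran-2-yl}benzene-1,3-diol | COc1cc(O)c(-c2cc3c(OC)c(C)c(O[Si](C(C)C)(C(C)C)C(C)C)cc3o2)c(O)c1 | intermediate
13 | 1-phenylprop-2-en-1-one (phenyl vinyl ketone) | C=CC(=O)c1ccccc1 | starting material
14 | 3-(2,4-dihydroxy-6-methoxy-3-{4-methoxy-5-methyl-6-[(triisopropylsilyl)oxy]-1-benzofuran-2-yl}phenyl)-1-phenylpropan-1-one | COc1cc(O)c(-c2cc3c(OC)c(C)c(O[Si](C(C)C)(C(C)C)C(C)C)cc3o2)c(O)c1CCC(=O)c1ccccc1 | intermediate
15 | 5-methoxy-8-{4-methoxy-5-methyl-6-[(triisopropylsilyl)oxy]-1-benzofuran-2-yl}-2-phenyl-4H-chromen-7-ol | COc1cc(O)c(-c2cc3c(OC)c(C)c(O[Si](C(C)C)(C(C)C)C(C)C)cc3o2)c2c1CC=C(c1ccccc1)O2 | intermediate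
16 | (2S)-5-methoxy-8-{4-methoxy-5-methyl-6-[(triisopropylsilyl)oxy]-1-benzofuran-2-yl}-2-phenyl-3,4-dihydro-2H-chromen-7-ol | COc1cc(O)c(-c2cc3c(OC)c(C)c(O[Si](C(C)C)(C(C)C)C(C)C)cc3o2)c2c1CC[C@@H](c1ccccc1)O2 | intermediate
17 | (2S)-8-(6-hydroxy-4-methoxy-5-methyl-1-benzofuran-2-yl)-5-methoxy-2-phenyl-3,4-dihydro-2H-chromen-7-ol | COc1cc(O)c(-c2cc3c(OC)c(C)c(O)cc3o2)c2c1CC[C@@H](c1ccccc1)O2 | target

**Step count and risks**
Total steps: 9. Longest linear sequence: 7 steps (steps 1, 2, 3, 6, 7, 8, 9).

Steps most likely to fail:

1. Step 8. The ion pair may be too loose for good facial discrimination in the hydride transfer. The oxocarbenium ion may also be captured by a second molecule of the electron-rich resorcinol before hydride arrives, or product 16 may undergo a second conjugate addition at C6. The fallback uses known chemistry, sets out from 12 and 13 and comes back at 16. The conjugate addition would be run alone with an achiral acid (diphenyl phosphate, 10 mol%, toluene, rt) and ketone 14 isolated. Noyori transfer hydrogenation with RuCl[(R,R)-TsDPEN](p-cymene) in HCO2H–Et3N should then give 4-[(3R)-3-hydroxy-3-phenylpropyl]-5-methoxy-2-{4-methoxy-5-methyl-6-[(triisopropylsilyl)oxy]-1-benzofuran-2-yl}benzene-1,3-diol F1. Intramolecular Mitsunobu etherification (PPh3, DIAD, THF, 0 °C) should close the O1–C2 bond with inversion through the only hydroxyl that can form a six-membered ring, giving 16.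

2. Step 3. Iodination may go to the ortho position beside OTIPS, or the ring may be iodinated twice. The fallback sets out from 4 and comes back at 5. It replaces electrophilic substitution by directed ortho-metalation. MOM protection (MOMCl, iPr2NEt, CH2Cl2) would give triisopropyl[3-methoxy-5-(methoxymethoxy)-2-methylphenoxy]silane F2. Lithiation with n-BuLi (THF, 0 °C) should occur at the position flanked by the two coordinating groups OMOM and OMe and not beside the non-coordinating OTIPS; an iodine quench at −78 °C would give [4-iodo-3-methoxy-5-(methoxymethoxy)-2-methylphenoxy]triisopropylsilane F3. Mild acid (TsOH, MeOH, rt) would then remove the MOM group and give 5.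

3. Step 6. Oxidative addition of palladium into the electron-rich, doubly ortho-substituted iodophenol may be slow, so that copper-mediated oxidative dimerisation consumes alkyne 9, or the sequence may stall before ring closure. The fallback sets out from 9 and 5 and comes back at 11. It is a palladium-free Castro–Stephens coupling with a preformed organocopper. Alkyne 9 with CuI in aqueous NH3–EtOH would give {[4-methoxy-2,6-bis(methoxymethoxy)phenyl]ethynyl}copper F4, isolated as a solid. Heating F4 with 5 in pyridine (115 °C, inert atmosphere) should effect substitution of the iodide and in situ cyclisation of alkynylphenol 10 to 11.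

**Further compounds**
F1 | step 8 | 4-[(3R)-3-hydroxy-3-phenylpropyl]-5-methoxy-2-{4-methoxy-5-methyl-6-[(triisopropylsilyl)oxy]-1-benzofuran-2-yl}benzene-1,3-diol | COc1cc(O)c(-c2cc3c(OC)c(C)c(O[Si](C(C)C)(C(C)C)C(C)C)cc3o2)c(O)c1CC[C@@H](O)c1ccccc1
F2 | step 3 | triisopropyl[3-methoxy-5-(methoxymethoxy)-2-methylphenoxy]silane | COCOc1cc(OC)c(C)c(O[Si](C(C)C)(C(C)C)C(C)C)c1
F3 | step 3 | [4-iodo-3-methoxy-5-(methoxymethoxy)-2-methylphenoxy]triisopropylsilane | COCOc1cc(O[Si](C(C)C)(C(C)C)C(C)C)c(C)c(OC)c1I
F4 | step 6 | {[4-methoxy-2,6-bis(methoxymethoxy)phenyl]ethynyl}copper | [Cu]C#Cc1c(OCOC)cc(OC)cc1OCOC
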